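The readings were computed for an exercise; scatter was added.

Count the J. E has taken up two J per L and G has taken 3, and that balance needs no rate constant.

the same everywhere: L 0.050 M

|  | J | remark | time |
|---|---|---|---|
| dusk | 0.057 M | run made earlier |  |
| dawn | 0.34 M | run made earlier |  |
| beta | 0.0480 M |  | 3.0 h |
| alpha | 0.120 M |  | 3.0 h |
| epsilon | 0.300 M |  | 3.0 h |

- dusk (time / min: E / %): 10.0: 1.7; 25.0: 5.6; 50.0: 10.6; 120: 18.2
- dawn (time / min: E / %): 15.0: 20.3; 40.0: 27.9; 80.0: 22.7; 120: 16.0

(standard deviation of a reading: 0.3 percentage points)

- which of the two there is more of at the end, beta (E / G)
- which of the two there is more of at the end, alpha (E / G)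
- which of the two there is more of at the end, epsilon (E / G)
- final E, as a percentage of the L charged, in beta
- final E, as a percentage of the L charged, in alpha
- final E, as a percentage of the L charged, in epsilon

- the analysis behind the earlier runs scatters by 0.3 percentage points, standard deviation
- a reading or a percentage of E counts all its forms, free or not

Let r be the equivalents of J charged per L, which is 2.40 in alpha. If a flask with r between two and 3 spends its J and nothing takes up more than 3, E cannot exceed 3 minus r as a share of the L charged, and anything left behind E lowers it further. This stoichiometric limit for alpha, 60.0%, is what I call the J ceiling.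

Two extreme versions of alpha bracket the answer. In the first, J attacks E from the moment it appears, so E rises and falls as a plain intermediate. In the second, J leaves E alone until everything before it has become E, so E ends on the ceiling and the remaining 40.0% lies beyond it.

Dawn tells me where to lean. Its E falls by 5.2 percentage points and then by a larger 6.7 points over equal spans of 40.0 min, whereas a loss proportional to E and J ought to shrink, although a dying feed would pull the same way. So I expect alpha to end below its ceiling but nearer the second version, with more E than G.

The forecast differs. Its final E is 22% in beta, 26.5% in alpha and 11.5% in epsilon, with the larger of the pair E, G and G, and it calls alpha “essentially a toss-up”.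

The flask gives final E of 15.0% in beta, 48.8% in alpha and 12.3% in epsilon, and alpha holds E well above its G of 14.9%.

    E + J → X + G (k = 0.0111 /M/s)
    D ⇌ E, rate k2*(cs2 - [E]) while solid is left; crystals form when [E] > cs2 (solubility = 0.800 mM, k = 0.00317 /s)
    E + J → Z (k = 0.0105 /M/s)
    L + J → X + Q (k = 0.0108 /M/s)
    Q + J → X + E (k = 0.00497 /M/s)

In alpha at 3.00 h, crystals D, which are counted in E, stand at 46.9% of the L charged. That E lies 11 points under the ceiling of 60.0%, with 21.1% still Q and 14.3% of the J free.

Alpha left until 12 h has the same r, so its ceiling stays 60.0%, and I expect E to stay under it. E there stands at 55.1%, with Q at 6.22% and 3.2% of the J free.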